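In this closed flask Q cannot hold more than E has lost, so I need two things from the run followed so far: how much E is lost by the asked time, and what part of that loss ends in Q.

all flasks: E 0.50 M
- north-west: Z 1 mM; the very flask that is asked about, followed so far
- flask: Z 1.0 mM; time 2.5 h

north-west run (percent of the E charged)

| time / min | J / % | D / % | Q / % | E / % |
|---|---|---|---|---|
| 20.0 | 0.5 | 4.6 | 8.8 | 86.9 |
| 40.0 | 0 | 7.0 | 16.1 | 76.2 |
| 60.0 | 1.2 | 10.6 | 23.0 | 66.6 |
| 80.0 | 1.5 | 12.5 | 28.9 | 58.7 |

(each reading ± 0.5 percentage points)

- the numbers in the tables scatter with a standard deviation of 0.5 percentage points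

* the largest share of what was charged as E, at 2.5 h belongs to (J / E / Q / D)
* the largest share itself, whichever of these holds it, in percent of the E charged

If [E] falls first order, the negative logarithm of the fraction left, divided by the time, is a rate constant k. The last reading gives 0.00666 min⁻¹ and the reading at 40.0 min gives 0.00680 min⁻¹, so I carry k forward, and at 2.5 h it leaves 36.8% of E.

At 80.0 min Q holds 28.9% of the 41.3% of E lost, which makes 70.0%; at 20.0 min the same ratio reads 67.2%, on a smaller loss with the same scatter. I call this ratio the branch share, the selectivity for Q, and I hold it constant.

So I expect 44.2% of Q, more than the E left and more than the 19.0% left for D and J together. Q passes E when the branch share times the E lost equals the E left, at 2.22 h, which is earlier than the asked time.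

The forecast says Q at 43.5%, lower than my figure, and sees parallel formation “with no sign of Q being consumed”.

    E → Q (k = 7.60 × 10⁻⁵ s⁻¹)
    E ⇌ D (K = 17.0, k = 3.80 × 10⁻⁵ s⁻¹)
    D + Z ⇌ J + Z, rate k3*[Z]*[D] forward; the back reaction follows from the equilibrium constant (K = 0.570, k = 0.0440 L mol⁻¹ s⁻¹)

At 2.5 h the flask holds Q at 42.8%, the largest share, with E at 36.0%, and the branch share reads 66.9%. E ran to Q and to D side by side, at the start to Q at twice the forward rate to D, while D went on to J, with Z at 100% of its charge at 2.50 h. The branch share as I read it gives the flask left until 4.0 h 56.2% of Q against its 53.9%, and the crossing I reckoned at 2.22 h falls later than 1.5 h. Left until 1.5 h, the flask has E on top at 54.1%, with Q at 30.7%.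

(Readings and results stem from a simulated flask for substances that don't exist, and the scatter is random.)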